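**Retrosynthetic overview**

1. The esters are put on last. The axial 6β-oxygen comes from a C6 ketone by hydroxyl-directed hydride delivery to the α face, so the decalin is first made with a 6α-silyloxy group.
2. The C8=C9 bond and the side chain come from the enol triflate of a C9 ketone and an sp3–sp2 Suzuki coupling. The second C4 methyl comes from hydromethylation of a C3=C4 alkene, and the 2α-acetate from Mitsunobu inversion of a 2β-alcohol.
3. C1–C2 and C5–C10 are cut together: a type 1 intramolecular Diels–Alder reaction of an acyclic deca-1,7,9-trien-3-one forms ring A (cycloaddition) and ring B (tether) in the same step.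
4. The enabling feature: ring A (C1, C2, C3, C4, C5, C10) is a six-membered carbocycle whose fusion atoms C5 and C10 are also joined by the four-carbon bridge C6–C7–C8–C9 of ring B. With a C3=C4 double bond written in, ring A is a cyclohexene; the quaternary C10 methyl is the α-methyl of an enone whose carbonyl is C9, and the C2 oxygen sits on the diene terminus (as boron).
5. The trienone comes from an anti aldol reaction of 2-methylpent-1-en-3-one with (R)-glyceraldehyde acetonide (sets C6, C7, C8), then Wittig and Takai–Utimoto olefinations (build the diene).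

Key step: step 8

Remark: labdane numbering is used throughout (ring carbons C1–C10, methyls C18/C19 on C4, C17 on C8, C20 on C10, side chain C11–C16); α is the face of H-5, β the face of C20. (R)-Glyceraldehyde acetonide and (E)-3-methylpent-2-en-4-yn-1-ol are taken as commercial single isomers.

**Route**

Step 1
Reactants: 1 2-methylpent-1-en-3-one; 2 (R)-2,2-dimethyl-1,3-dioxolane-4-carbaldehyde
Product: 4 (4R,5S)-5-[(4R)-2,2-dimethyl-1,3-dioxolan-4-yl]-5-hydroxy-2,4-dimethylpent-1-en-3-one, via enol borinate 3 (not isolated)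
Conditions: 1, Cy2BCl, Et3N, Et2O, 0 °C; then 2, −78 → −20 °C; H2O2, MeOH, pH 7 buffer, 0 °C
Reagents that add atoms: none
Why: Boron-mediated anti aldol reaction: Cy2BCl/Et3N gives the (E)-enol borinate 3, whose closed chair-like transition state places the C7 hydroxyl and C8 methyl anti (C8 R), while Felkin-type 1,2-induction by the α-oxygen of 2 sets C7 (S) anti to the C6 oxygen, so all three tether stereocentres come from one substrate-controlled step.

Step 2
Reactants: 4
Product: 5 (4R,5S)-5-[(tert-butyldimethylsilyl)oxy]-5-[(4R)-2,2-dimethyl-1,3-dioxolan-4-yl]-2,4-dimethylpent-1-en-3-one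
Conditions: TBSOTf, 2,6-lutidine, CH2Cl2, −78 °C
Reagents that add atoms: tert-butyldimethylsilyl trifluoromethanesulfonate, CC(C)(C)[Si](C)(C)OS(=O)(=O)C(F)(F)F
Why: Silyl ether formation under non-basic conditions (no retro-aldol or elimination of the β-hydroxy ketone); TBS is chosen to outlast the TES ethers of step 4.

Step 3
Reactants: 5
Product: 6 (4R,5S,6R)-5-[(tert-butyldimethylsilyl)oxy]-6,7-dihydroxy-2,4-dimethylhept-1-en-3-one
Conditions: AcOH/H2O/THF (3:1:1), 40 °C
Reagents that add atoms: none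
Why: Acid hydrolysis of the terminal isopropylidene acetal, under which the secondary TBS ether should be stable.

Step 4
Reactants: 6
Product: 7 (4R,5S,6R)-5-[(tert-butyldimethylsilyl)oxy]-2,4-dimethyl-6,7-bis[(triethylsilyl)oxy]hept-1-en-3-one
Conditions: TESOTf, 2,6-lutidine, CH2Cl2, −78 °C
Reagents that add atoms: triethylsilyl trifluoromethanesulfonate, CC[Si](CC)(CC)OS(=O)(=O)C(F)(F)F
Why: Silylation of both hydroxyls; the primary TES ether is the latent C5 aldehyde and the secondary one is the C6 group that is removed alone in step 15.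

Step 5
Reactants: 7
Product: 8 (2S,3S,4R)-3-[(tert-butyldimethylsilyl)oxy]-4,6-dimethyl-5-oxo-2-[(triethylsilyl)oxy]hept-6-enal
Conditions: (COCl)2, DMSO, CH2Cl2, −78 → −30 °C; Et3N, −78 → 0 °C
Reagents that add atoms: none
Why: Swern oxidation in which the primary triethylsilyl ether is cleaved by the chlorosulfonium reagent and oxidised in the same flask while the secondary TES and TBS ethers stay, a known chemoselective variant.

Step 6
Reactants: 8
Product: 9 (2E,4R,5S,6R)-5-[(tert-butyldimethylsilyl)oxy]-2,6,8-trimethyl-7-oxo-4-[(triethylsilyl)oxy]nona-2,8-dienal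
Conditions: Ph3P=C(CH3)CHO, toluene, 70 °C
Reagents that add atoms: 2-(triphenylphosphoranylidene)propanal, CC(C=O)=P(c1ccccc1)(c1ccccc1)c1ccccc1
Why: Wittig olefination with a stabilised ylide should give the (E)-2-methyl enal (C4 methyl cis to C6) under neutral conditions that neither epimerise the α-silyloxy aldehyde nor touch the enone.

Step 7
Reactants: 9
Product: 10 (4R,5S,6R,7E,9E)-5-[(tert-butyldimethylsilyl)oxy]-2,4,8-trimethyl-10-(4,4,5,5-tetramethyl-1,3,2-dioxaborolan-2-yl)-6-[(triethylsilyl)oxy]deca-1,7,9-trien-3-one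
Conditions: Cl2CHBpin, CrCl2, LiI, THF, 25 °C
Reagents that add atoms: 2-(dichloromethyl)-4,4,5,5-tetramethyl-1,3,2-dioxaborolane, ClC(Cl)B1OC(C)(C)C(C)(C)O1
Why: Takai–Utimoto borylolefination: the geminal dichromium reagent adds to the aldehyde only (the ketone is left) and gives the (E)-alkenylboronate, completing the (E,E)-diene.

Step 8
Reactants: 10
Product: 12 7α-(tert-butyldimethylsilyloxy)-2β-hydroxy-4,8α,10β-trimethyl-6α-(triethylsilyloxy)-5αH-trans-decal-3-en-9-one, via allylboronate 11 (not isolated)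
Conditions: toluene (0.01 M), BHT, 110 °C; then NaBO3·4H2O, THF/H2O, 25 °C
Reagents that add atoms: sodium perborate, [Na+].[Na+].O[B-]1(O)OO[B-](O)(O)OO1
Why: Thermal type 1 intramolecular Diels–Alder reaction of a deca-1,7,9-trien-3-one: the (E,E)-dienylboronate C2=C3–C4=C5 adds suprafacially to the isopropenyl group C1=C10 activated by the C9 ketone, forming C1–C2 and C5–C10 in one concerted, asynchronous event, and allylboronate 11 is oxidised in the same flask with retention at C2; the closest precedents are cyclisations of 2-substituted deca-1,7,9-trien-3-ones to angular-methyl octalones and Diels–Alder/oxidation sequences of 1-boryl dienes. Ring A is the new cyclohexene closed by the two forming bonds ([4+2]); ring B is the six-membered ring closed through the four-atom tether C6–C9 in the fused mode with a chair-like tether. C5 is controlled by 1,3-allylic strain between the C4 methyl and C6: the C6–H bond lies in the diene plane, C7 can reach the dienophile from one face only and the OTES group points away from the forming bond, so OTES ends up equatorial (6α) and H-5 α; the same chair keeps the C8 methyl equatorial and the C7 OTBS axial, whereas attack on the other face would need OTES eclipsed with the C4 methyl and the C8 methyl axial under C20. C10 is controlled by the exo placement of the tether carbonyl (C10 methyl endo, the usual preference of α-methyl enones), which gives the trans ring fusion with C20 β. C2 follows from the (E) geometry of C2=C3: boron, and then hydroxyl, is cis to C6, that is 2β. The step needs π-facial and exo/endo selectivity, secured as described; regiochemistry is fixed by the tether.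

Step 9
Reactants: 12
Product: 13 2α-acetoxy-7α-(tert-butyldimethylsilyloxy)-4,8α,10β-trimethyl-6α-(triethylsilyloxy)-5αH-trans-decal-3-en-9-one
Conditions: AcOH, PPh3, DIAD, THF, 0 → 25 °C
Reagents that add atoms: acetic acid, CC(=O)O
Why: Mitsunobu reaction: SN2 displacement of the activated pseudo-axial allylic 2β-oxygen by acetate from the open α face inverts C2 and installs the final 2α-acetate; SN2' attack at the fully substituted C4 is not expected.

Step 10
Reactants: 13
Product: 15 2α-acetoxy-7α-(tert-butyldimethylsilyloxy)-4,4,8α,10β-tetramethyl-6α-(triethylsilyloxy)-5αH-trans-decalin-9-one, via sulfonylhydrazide 14 (not isolated)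
Conditions: (CH2O)n, n-C8H17SO2NHNH2, Fe(acac)3 (sub-stoichiometric), PhSiH3, THF/MeOH, 25 °C; then NaHCO3, MeOH, 60 °C
Reagents that add atoms: formaldehyde (as paraformaldehyde), C=O
Why: Iron-hydride hydrogen-atom-transfer (Markovnikov) hydromethylation: H adds to C3, the tertiary C4 radical adds to the formaldehyde sulfonylhydrazone, and adduct 14 loses sulfinate and N2 on warming to leave the second C4 methyl; C3=C4 is the only alkene present and no stereocentre is created.

Step 11
Reactants: 15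
Product: 16 2α-acetoxy-7α-(tert-butyldimethylsilyloxy)-4,4,8,10β-tetramethyl-6α-(triethylsilyloxy)-5αH-trans-decal-8-en-9-yl trifluoromethanesulfonate
Conditions: Tf2O, 2,6-di-tert-butyl-4-methylpyridine, CH2Cl2, 0 → 25 °C
Reagents that add atoms: trifluoromethanesulfonic anhydride, O=S(=O)(OS(=O)(=O)C(F)(F)F)C(F)(F)F
Why: Enol triflate formation with triflic anhydride and a hindered pyridine (no enolate, so the acetate is safe); C10 is quaternary, so only the C8 hydrogen can be lost and the sacrificial C8 stereocentre becomes an alkene carbon of C8=C9.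

Step 12
Reactants: 17 (E)-3-methylpent-2-en-4-yn-1-ol
Product: 18 1-methoxy-4-({[(2E)-3-methylpent-2-en-4-yn-1-yl]oxy}methyl)benzene
Conditions: NaH, PMBCl, Bu4NI (cat.), THF/DMF, 0 → 25 °C
Reagents that add atoms: 4-methoxybenzyl chloride, COc1ccc(CCl)cc1
Why: Williamson ether synthesis; the PMB ether survives all later fluoride and acid steps and is removed oxidatively at the end.

Step 13
Reactants: 18
Product: 19 1-methoxy-4-({[(2E)-3-methylpenta-2,4-dien-1-yl]oxy}methyl)benzene
Conditions: H2 (1 atm), Pd/CaCO3/Pb(OAc)2, quinoline, hexane/EtOAc, 25 °C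
Reagents that add atoms: none
Why: Lindlar semi-hydrogenation of the terminal alkyne to the vinyl group; the trisubstituted (E)-alkene is not affected.

Step 14
Reactants: 16; 19
Product: 21 2α-acetoxy-7α-(tert-butyldimethylsilyloxy)-15-(4-methoxybenzyloxy)-6α-(triethylsilyloxy)labda-8,13E-diene, via alkylborane 20 (not isolated)
Conditions: 19, 9-BBN, THF, 0 → 25 °C; then 16, Pd(dppf)Cl2, AsPh3, K3PO4 (aq), DMF, 50 °C
Reagents that add atoms: none
Why: Hydroboration/B-alkyl Suzuki–Miyaura coupling: 9-BBN adds to the terminal vinyl group with boron on C11, and the primary alkylborane 20 couples with the hindered cyclohexenyl triflate (of the 2,6,6-trimethylcyclohexenyl triflate type), forming C9–C11 with the alkene position fixed.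

Step 15
Reactants: 21
Product: 22 2α-acetoxy-7α-(tert-butyldimethylsilyloxy)-15-(4-methoxybenzyloxy)labda-8,13E-dien-6α-ol
Conditions: PPTS, MeOH/CH2Cl2, 0 °C
Reagents that add atoms: none
Why: Acid-catalysed methanolysis that distinguishes the silyl groups: the TES ether is cleaved much faster than the secondary TBS ether, freeing only the 6α-hydroxyl.

Step 16
Reactants: 22
Product: 23 2α-acetoxy-7α-(tert-butyldimethylsilyloxy)-15-(4-methoxybenzyloxy)labda-8,13E-dien-6-one
Conditions: Dess–Martin periodinane, NaHCO3, CH2Cl2, 25 °C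
Reagents that add atoms: none
Why: Dess–Martin oxidation under buffered, non-enolising conditions removes the wrongly configured C6 stereocentre without moving the C8=C9 bond or epimerising C5 or C7.

Step 17
Reactants: 23
Product: 24 2α-acetoxy-7α-hydroxy-15-(4-methoxybenzyloxy)labda-8,13E-dien-6-one
Conditions: HF·pyridine, pyridine, THF, 0 → 25 °C
Reagents that add atoms: none
Why: Fluoride-mediated desilylation under slightly acidic conditions, which avoids base-induced enolisation of the α-hydroxy-β,γ-unsaturated ketone; 24 is used at once.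

Step 18
Reactants: 24
Product: 25 2α-acetoxy-15-(4-methoxybenzyloxy)labda-8,13E-diene-6β,7α-diol
Conditions: Me4NBH(OAc)3, MeCN/AcOH, −30 °C
Reagents that add atoms: none
Why: Hydroxyl-directed triacetoxyborohydride reduction: the 7α-hydroxyl binds boron and delivers hydride to the α face of C6, the β face being shielded in addition by the syn-axial C19 and C20 methyls, giving the axial 6β-alcohol (6S) and the trans-diaxial 6β,7α-diol.

Step 19
Reactants: 25
Product: 26 2α,7α-diacetoxy-15-(4-methoxybenzyloxy)labda-8,13E-dien-6β-ol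
Conditions: Ac2O, pyridine, DMAP (cat.), CH2Cl2, 0 °C
Reagents that add atoms: acetic anhydride, CC(=O)OC(C)=O
Why: Selective acylation: the allylic 7α-hydroxyl is acetylated, while the 6β-hydroxyl, syn-axial to two methyl groups, should not react under these mild conditions.

Step 20
Reactants: 26
Product: 27 2α,7α-diacetoxy-15-(4-methoxybenzyloxy)labda-8,13E-dien-6β-yl 3-methylbutanoate
Conditions: (iPrCH2CO)2O, DMAP, Et3N, toluene, 80 °C
Reagents that add atoms: 3-methylbutanoic anhydride, CC(C)CC(=O)OC(=O)CC(C)C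
Why: DMAP-catalysed acyl transfer from the anhydride under forcing conditions esterifies the remaining hindered axial hydroxyl; acyl migration between the trans-diaxial C6 and C7 oxygens is geometrically impossible.

Step 21
Reactants: 27
Product: 28 2α,7α-diacetoxy-15-hydroxylabda-8,13E-dien-6β-yl 3-methylbutanoate (CNP0257091.1)
Conditions: DDQ, CH2Cl2/pH 7 buffer, 0 °C
Reagents that add atoms: none
Why: Oxidative cleavage of the 4-methoxybenzyl ether with DDQ in wet solvent, which leaves the three esters and both alkenes and frees the C15 allylic alcohol.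

**Compound list**

1 | 2-methylpent-1-en-3-one | C=C(C)C(=O)CC | starting material
2 | (R)-2,2-dimethyl-1,3-dioxolane-4-carbaldehyde | O=C[C@H]1COC(C)(C)O1 | starting material
3 | dicyclohexyl{[(3E)-2-methylpenta-1,3-dien-3-yl]oxy}borane | C/C=C(/OB(C1CCCCC1)C1CCCCC1)C(C)=C | intermediate
4 | (4R,5S)-5-[(4R)-2,2-dimethyl-1,3-dioxolan-4-yl]-5-hydroxy-2,4-dimethylpent-1-en-3-one | C=C(C)C(=O)[C@H](C)[C@H](O)[C@H]1COC(C)(C)O1 | intermediate
5 | (4R,5S)-5-[(tert-butyldimethylsilyl)oxy]-5-[(4R)-2,2-dimethyl-1,3-dioxolan-4-yl]-2,4-dimethylpent-1-en-3-one | C=C(C)C(=O)[C@H](C)[C@H](O[Si](C)(C)C(C)(C)C)[C@H]1COC(C)(C)O1 | intermediate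
6 | (4R,5S,6R)-5-[(tert-butyldimethylsilyl)oxy]-6,7-dihydroxy-2,4-dimethylhept-1-en-3-one | C=C(C)C(=O)[C@H](C)[C@H](O[Si](C)(C)C(C)(C)C)[C@H](O)CO | intermediate
7 | (4R,5S,6R)-5-[(tert-butyldimethylsilyl)oxy]-2,4-dimethyl-6,7-bis[(triethylsilyl)oxy]hept-1-en-3-one | C=C(C)C(=O)[C@H](C)[C@H](O[Si](C)(C)C(C)(C)C)[C@H](O[Si](CC)(CC)CC)CO[Si](CC)(CC)CC | intermediate
8 | (2S,3S,4R)-3-[(tert-butyldimethylsilyl)oxy]-4,6-dimethyl-5-oxo-2-[(triethylsilyl)oxy]hept-6-enal | C=C(C)C(=O)[C@H](C)[C@H](O[Si](C)(C)C(C)(C)C)[C@H](O[Si](CC)(CC)CC)C=O | intermediate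
9 | (2E,4R,5S,6R)-5-[(tert-butyldimethylsilyl)oxy]-2,6,8-trimethyl-7-oxo-4-[(triethylsilyl)oxy]nona-2,8-dienal | C=C(C)C(=O)[C@H](C)[C@H](O[Si](C)(C)C(C)(C)C)[C@H](O[Si](CC)(CC)CC)/C=C(C)/C=O | intermediate
10 | (4R,5S,6R,7E,9E)-5-[(tert-butyldimethylsilyl)oxy]-2,4,8-trimethyl-10-(4,4,5,5-tetramethyl-1,3,2-dioxaborolan-2-yl)-6-[(triethylsilyl)oxy]deca-1,7,9-trien-3-one | C=C(C)C(=O)[C@H](C)[C@H](O[Si](C)(C)C(C)(C)C)[C@H](O[Si](CC)(CC)CC)/C=C(C)/C=C/B1OC(C)(C)C(C)(C)O1 | intermediate
11 | 7α-(tert-butyldimethylsilyloxy)-4,8α,10β-trimethyl-2β-(4,4,5,5-tetramethyl-1,3,2-dioxaborolan-2-yl)-6α-(triethylsilyloxy)-5αH-trans-decal-3-en-9-one | CC1(C)OB(OC1(C)C)[C@@H]1C=C(C)[C@@H]2[C@@H](O[Si](CC)(CC)CC)[C@@H](O[Si](C)(C)C(C)(C)C)[C@@H](C)C(=O)[C@@]2(C)C1 | intermediate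
12 | 7α-(tert-butyldimethylsilyloxy)-2β-hydroxy-4,8α,10β-trimethyl-6α-(triethylsilyloxy)-5αH-trans-decal-3-en-9-one | O[C@@H]1C=C(C)[C@@H]2[C@@H](O[Si](CC)(CC)CC)[C@@H](O[Si](C)(C)C(C)(C)C)[C@@H](C)C(=O)[C@@]2(C)C1 | intermediate
13 | 2α-acetoxy-7α-(tert-butyldimethylsilyloxy)-4,8α,10β-trimethyl-6α-(triethylsilyloxy)-5αH-trans-decal-3-en-9-one | CC(=O)O[C@H]1C=C(C)[C@@H]2[C@@H](O[Si](CC)(CC)CC)[C@@H](O[Si](C)(C)C(C)(C)C)[C@@H](C)C(=O)[C@@]2(C)C1 | intermediate
14 | 2α-acetoxy-7α-(tert-butyldimethylsilyloxy)-4,8α,10β-trimethyl-4-{[2-(octylsulfonyl)hydrazinyl]methyl}-6α-(triethylsilyloxy)-5αH-trans-decalin-9-one (either C4 epimer) | CC(=O)O[C@H]1CC(C)(CNNS(=O)(=O)CCCCCCCC)[C@@H]2[C@@H](O[Si](CC)(CC)CC)[C@@H](O[Si](C)(C)C(C)(C)C)[C@@H](C)C(=O)[C@@]2(C)C1 | intermediate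
15 | 2α-acetoxy-7α-(tert-butyldimethylsilyloxy)-4,4,8α,10β-tetramethyl-6α-(triethylsilyloxy)-5αH-trans-decalin-9-one | CC(=O)O[C@H]1CC(C)(C)[C@@H]2[C@@H](O[Si](CC)(CC)CC)[C@@H](O[Si](C)(C)C(C)(C)C)[C@@H](C)C(=O)[C@@]2(C)C1 | intermediate
16 | 2α-acetoxy-7α-(tert-butyldimethylsilyloxy)-4,4,8,10β-tetramethyl-6α-(triethylsilyloxy)-5αH-trans-decal-8-en-9-yl trifluoromethanesulfonate | CC(=O)O[C@H]1CC(C)(C)[C@@H]2[C@@H](O[Si](CC)(CC)CC)[C@@H](O[Si](C)(C)C(C)(C)C)C(C)=C(OS(=O)(=O)C(F)(F)F)[C@@]2(C)C1 | intermediate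
17 | (E)-3-methylpent-2-en-4-yn-1-ol | C#C/C(C)=C/CO | starting material
18 | 1-methoxy-4-({[(2E)-3-methylpent-2-en-4-yn-1-yl]oxy}methyl)benzene | C#C/C(C)=C/COCc1ccc(OC)cc1 | intermediate
19 | 1-methoxy-4-({[(2E)-3-methylpenta-2,4-dien-1-yl]oxy}methyl)benzene | C=C/C(C)=C/COCc1ccc(OC)cc1 | intermediate
20 | 9-[(3E)-5-(4-methoxybenzyloxy)-3-methylpent-3-en-1-yl]-9-borabicyclo[3.3.1]nonane | COc1ccc(COC/C=C(C)/CCB2C3CCCC2CCC3)cc1 | intermediate
21 | 2α-acetoxy-7α-(tert-butyldimethylsilyloxy)-15-(4-methoxybenzyloxy)-6α-(triethylsilyloxy)labda-8,13E-diene | CC(=O)O[C@H]1CC(C)(C)[C@@H]2[C@@H](O[Si](CC)(CC)CC)[C@@H](O[Si](C)(C)C(C)(C)C)C(C)=C(CC/C(C)=C/COCc3ccc(OC)cc3)[C@@]2(C)C1 | intermediate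
22 | 2α-acetoxy-7α-(tert-butyldimethylsilyloxy)-15-(4-methoxybenzyloxy)labda-8,13E-dien-6α-ol | CC(=O)O[C@H]1CC(C)(C)[C@@H]2[C@@H](O)[C@@H](O[Si](C)(C)C(C)(C)C)C(C)=C(CC/C(C)=C/COCc3ccc(OC)cc3)[C@@]2(C)C1 | intermediate
23 | 2α-acetoxy-7α-(tert-butyldimethylsilyloxy)-15-(4-methoxybenzyloxy)labda-8,13E-dien-6-one | CC(=O)O[C@H]1CC(C)(C)[C@@H]2C(=O)[C@@H](O[Si](C)(C)C(C)(C)C)C(C)=C(CC/C(C)=C/COCc3ccc(OC)cc3)[C@@]2(C)C1 | intermediate
24 | 2α-acetoxy-7α-hydroxy-15-(4-methoxybenzyloxy)labda-8,13E-dien-6-one | CC(=O)O[C@H]1CC(C)(C)[C@@H]2C(=O)[C@@H](O)C(C)=C(CC/C(C)=C/COCc3ccc(OC)cc3)[C@@]2(C)C1 | intermediate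
25 | 2α-acetoxy-15-(4-methoxybenzyloxy)labda-8,13E-diene-6β,7α-diol | CC(=O)O[C@H]1CC(C)(C)[C@@H]2[C@H](O)[C@@H](O)C(C)=C(CC/C(C)=C/COCc3ccc(OC)cc3)[C@@]2(C)C1 | intermediate
26 | 2α,7α-diacetoxy-15-(4-methoxybenzyloxy)labda-8,13E-dien-6β-ol | CC(=O)O[C@H]1CC(C)(C)[C@@H]2[C@H](O)[C@@H](OC(C)=O)C(C)=C(CC/C(C)=C/COCc3ccc(OC)cc3)[C@@]2(C)C1 | intermediate
27 | 2α,7α-diacetoxy-15-(4-methoxybenzyloxy)labda-8,13E-dien-6β-yl 3-methylbutanoate | CC(=O)O[C@H]1CC(C)(C)[C@@H]2[C@H](OC(=O)CC(C)C)[C@@H](OC(C)=O)C(C)=C(CC/C(C)=C/COCc3ccc(OC)cc3)[C@@]2(C)C1 | intermediate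
28 | 2α,7α-diacetoxy-15-hydroxylabda-8,13E-dien-6β-yl 3-methylbutanoate | CC(=O)O[C@H]1CC(C)(C)[C@@H]2[C@H](OC(=O)CC(C)C)[C@@H](OC(C)=O)C(C)=C(CC/C(C)=C/CO)[C@@]2(C)C1 | target

**Step count and risks**

Total step count: 21. Longest linear sequence: 19 steps (steps 1–11 and 14–21); steps 12–13 make the side-chain diene.

Steps most likely to fail:

Step 8. The boryl group lowers the reactivity of the diene, so the cycloaddition may be slow at 110 °C; at the temperature then needed, the carbonyl-endo pathway (cis ring fusion, wrong C10) or thermal loss of boron may compete.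

Step 10. The tertiary C4 radical may be reduced before it adds to the hydrazone (net hydrogenation to a secondary methyl), or add too slowly next to the ring fusion; acid released in the thermolysis may also cleave the TES ether. The fallback sets out from 13. Cyclopropanation of the C3=C4 bond (Et2Zn, CH2I2, CF3CO2H, CH2Cl2, 0 °C) would give 2α-acetoxy-7α-(tert-butyldimethylsilyloxy)-4,8α,10β-trimethyl-3,4-methano-6α-(triethylsilyloxy)-5αH-trans-decalin-9-one F1. Hydrogenolysis of the less hindered C3–CH2 cyclopropane bond (H2, PtO2, EtOAc/AcOH, 25 °C) turns the bridging carbon into the second C4 methyl and comes back at 15.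

Step 20. Acyl transfer to the 6β-hydroxyl, syn-axial to C19 and C20 and flanked by the 7α-acetate, may be too slow; forcing conditions may then cause acetyl scrambling or ionisation of the allylic C7 acetate. The fallback sets out from ketone 23 and acylates the alkoxide as it is formed. Reduction with LiBH(s-Bu)3 (THF, −78 °C, equatorial attack from the α face) and trapping of the lithium alkoxide in the same flask with 3-methylbutanoyl chloride would give 2α-acetoxy-7α-(tert-butyldimethylsilyloxy)-15-(4-methoxybenzyloxy)labda-8,13E-dien-6β-yl 3-methylbutanoate F2. HF·pyridine would remove the C7 silyl ether to give 2α-acetoxy-7α-hydroxy-15-(4-methoxybenzyloxy)labda-8,13E-dien-6β-yl 3-methylbutanoate F3, and acetylation (Ac2O, pyridine, DMAP) comes back at 27.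

Further compounds
F1 | step 10 | 2α-acetoxy-7α-(tert-butyldimethylsilyloxy)-4,8α,10β-trimethyl-3,4-methano-6α-(triethylsilyloxy)-5αH-trans-decalin-9-one (either cyclopropane face) | CC(=O)O[C@H]1C3CC3(C)[C@@H]2[C@@H](O[Si](CC)(CC)CC)[C@@H](O[Si](C)(C)C(C)(C)C)[C@@H](C)C(=O)[C@@]2(C)C1
F2 | step 20 | 2α-acetoxy-7α-(tert-butyldimethylsilyloxy)-15-(4-methoxybenzyloxy)labda-8,13E-dien-6β-yl 3-methylbutanoate | CC(=O)O[C@H]1CC(C)(C)[C@@H]2[C@H](OC(=O)CC(C)C)[C@@H](O[Si](C)(C)C(C)(C)C)C(C)=C(CC/C(C)=C/COCc3ccc(OC)cc3)[C@@]2(C)C1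
F3 | step 20 | 2α-acetoxy-7α-hydroxy-15-(4-methoxybenzyloxy)labda-8,13E-dien-6β-yl 3-methylbutanoate | CC(=O)O[C@H]1CC(C)(C)[C@@H]2[C@H](OC(=O)CC(C)C)[C@@H](O)C(C)=C(CC/C(C)=C/COCc3ccc(OC)cc3)[C@@]2(C)C1
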